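## Retrosynthetic overview

1. Structural feature: ring A carries three neighbouring carbons, C1 (CO2Me), C2 (diaryl C=O) and C3 (OMe). The C1–C2 bond is read as an aryne bond next to the C3 methoxy group, so C1 takes a carbon nucleophile and C2 a carbon electrophile.
2. Target 31 ⇐ debenzylation, acetylation, MOM removal and esterification ⇐ keto acid 27 ⇐ oxygenation at C3 of phthalide 23 ⇐ hydrolysis of iminoisobenzofuran 22.
3. 22 ⇐ silylaryl triflate 11 + t-BuNC 18 (future ester carbon) + ring B aldehyde 17 (future ketone carbon). The five-membered O-ring closed here is the only ring made, and step 12 opens it again. Both benzene rings are bought.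
4. 11 ⇐ phloroglucinol 1 via the symmetric 2-bromoresorcinol 6, with bromine set between two carbamates and silicon brought in last by a retro-Brook shift. 17 ⇐ orcinol 12 by Bn/MOM differentiation and ortho-lithiation/formylation.

Key step: step 10

Remark: the target has no stereocentre. The single carbinol centre in 21, 22, 23 and 25 is carried as a racemate and is erased in step 12. Keto acid 27 is drawn in its open form, although it can also exist as its 3-hydroxyphthalide tautomer.

## Route

Step 1
Reactants: 1 phloroglucinol
Product: 2 5-(benzyloxy)benzene-1,3-diol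
Conditions: BnBr (0.33 equiv), K2CO3 (0.4 equiv), DMF, rt to 50 °C; surplus 1 removed by water wash
Reagents that add atoms: benzyl bromide, BrCc1ccccc1
Why: Williamson ether synthesis on a triol with three equivalent hydroxyls, so only one mono-ether exists and the threefold surplus of 1 should hold back further benzylation.

Step 2
Reactants: 2 5-(benzyloxy)benzene-1,3-diol
Product: 3 5-(benzyloxy)-1,3-phenylene bis(N,N-diethylcarbamate)
Conditions: Et2NCOCl (2.5 equiv), K2CO3, MeCN, reflux
Reagents that add atoms: N,N-diethylcarbamoyl chloride, CCN(CC)C(=O)Cl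
Why: Exhaustive O-carbamoylation of both phenols installs two strong directing groups on either side of C2 and keeps the molecule symmetric.

Step 3
Reactants: 3 5-(benzyloxy)-1,3-phenylene bis(N,N-diethylcarbamate)
Product: 5 5-(benzyloxy)-2-bromo-1,3-phenylene bis(N,N-diethylcarbamate), via aryllithium 4 (not isolated)
Conditions: s-BuLi, TMEDA, THF, −78 °C; BrCl2CCCl2Br, −78 °C to rt
Reagents that add atoms: 1,2-dibromo-1,1,2,2-tetrachloroethane, BrC(Cl)(Cl)C(Cl)(Cl)Br
Why: Directed ortho metalation, in which C2–H between two O-carbamates should be removed faster than C4/C6–H (one carbamate, one benzyl ether) or the benzylic CH2, and fast halophilic trapping at −78 °C precedes any anionic ortho-Fries shift.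

Step 4
Reactants: 5 5-(benzyloxy)-2-bromo-1,3-phenylene bis(N,N-diethylcarbamate)
Product: 6 5-(benzyloxy)-2-bromobenzene-1,3-diol
Conditions: NaOH, EtOH/H2O, reflux; then 1 M HCl
Reagents that add atoms: none
Why: Alkaline acyl-oxygen hydrolysis of the aryl carbamates, which the aryl bromide and benzyl ether tolerate and which is harmless here because no acid- or base-labile arylsilane is present yet.

Step 5
Reactants: 6 5-(benzyloxy)-2-bromobenzene-1,3-diol
Product: 7 5-(benzyloxy)-2-bromo-3-methoxyphenol
Conditions: MeI (1.0 equiv), K2CO3 (1.0 equiv), acetone, rt; unreacted 6 recycled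
Reagents that add atoms: iodomethane, CI
Why: Williamson monomethylation of a diol with two equivalent hydroxyls, so either oxygen gives the same product and limiting MeI should restrain dimethylation, as in the usual preparation of 2-bromo-3-methoxyphenol from 2-bromoresorcinol.

Step 6
Reactants: 7 5-(benzyloxy)-2-bromo-3-methoxyphenol
Product: 11 5-(benzyloxy)-3-methoxy-2-(trimethylsilyl)phenyl trifluoromethanesulfonate, via silyl ether 8 (not isolated), via aryllithium 9 (not isolated), via lithium phenoxide 10 (not isolated)
Conditions: (Me3Si)2NH, THF, reflux, then evaporate; n-BuLi, THF, −78 °C; Tf2O, −78 °C to rt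
Reagents that add atoms: hexamethyldisilazane, C[Si](C)(C)N[Si](C)(C)C; trifluoromethanesulfonic anhydride, O=S(=O)(OS(=O)(=O)C(F)(F)F)C(F)(F)F
Why: The standard one-flask sequence from o-bromophenols to o-silylaryl triflates (O-silylation, Br–Li exchange, retro-Brook O-to-C silyl shift, O-triflation), which places silicon exactly at the former C–Br carbon and keeps the very electron-rich arylsilane out of all earlier phenol chemistry.

Step 7
Reactants: 12 orcinol
Product: 13 3-(benzyloxy)-5-methylphenol
Conditions: BnBr (0.5 equiv), K2CO3 (0.6 equiv), DMF, rt; surplus 12 removed by water wash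
Reagents that add atoms: benzyl bromide, BrCc1ccccc1
Why: Williamson ether synthesis on a diol with equivalent hydroxyls, using surplus 12 to favour the mono-ether that will later become the free ring B phenol.

Step 8
Reactants: 13 3-(benzyloxy)-5-methylphenol
Product: 14 1-(benzyloxy)-3-(methoxymethoxy)-5-methylbenzene
Conditions: NaH, MOMCl, DMF, 0 °C to rt
Reagents that add atoms: chloromethyl methyl ether, COCCl
Why: Phenoxide alkylation gives the MOM acetal, which marks the future acetate oxygen, is orthogonal to benzyl, and directs lithiation well.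

Step 9
Reactants: 14 1-(benzyloxy)-3-(methoxymethoxy)-5-methylbenzene
Product: 17 2-(benzyloxy)-6-(methoxymethoxy)-4-methylbenzaldehyde, via aryllithium 15 (not isolated), via lithium hemiaminal alkoxide 16 (not isolated)
Conditions: n-BuLi, TMEDA, THF, 0 °C; DMF, 0 °C to rt; H2O
Reagents that add atoms: N,N-dimethylformamide, CN(C)C=O
Why: Directed ortho metalation at the one C–H flanked by both oxygen substituents (cooperative OMOM/OBn direction, as in the lithiation of 1,3-dialkoxybenzenes), followed by formylation with DMF.

Step 10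
Reactants: 11 5-(benzyloxy)-3-methoxy-2-(trimethylsilyl)phenyl trifluoromethanesulfonate; 17 2-(benzyloxy)-6-(methoxymethoxy)-4-methylbenzaldehyde; 18 tert-butyl isocyanide
Product: 22 rac-N-tert-butyl-6-(benzyloxy)-3-[2-(benzyloxy)-6-(methoxymethoxy)-4-methylphenyl]-4-methoxyisobenzofuran-1(3H)-imine, via aryne 19 (not isolated), via nitrilium aryl anion 20 (not isolated), via nitrilium alkoxide 21 (not isolated)
Conditions: 11 (1 equiv), 18 (1.5 equiv), 17 (2 equiv), KF, 18-crown-6, THF, 0 °C to rt; chromatography on Et3N-deactivated silica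
Reagents that add atoms: none
Why: Fluoride attacks silicon of 11 and triflate leaves to give aryne 19, whose C1≡C2 bond is polarised and distorted by the inductively withdrawing C3 methoxy group, so the isocyanide carbon of 18 adds at the remote C1 and the charge settles at C2 next to the C–O bond (zwitterion 20). The C2 aryl anion then adds to the formyl carbon of 17 to give alkoxide 21, helped by the linear and sterically small nitrilium neighbour, so the crowded carbon is built at the sp3 carbinol level and not as a tetra-ortho-substituted ketone. The alkoxide closes onto the nitrilium carbon in a 5-exo-dig mode, forming the five-membered iminoisobenzofuran ring, so C1–C, C2–C and O–C bonds all arise in one operation. This is the known aryne–isocyanide–aldehyde three-component coupling, which is regioselective with 3-methoxybenzyne. The one new stereocentre (C3 of the heterocycle) has no controlling element, should form as a racemate, and is erased in step 12. The step needs site selectivity on the aryne, secured by the C3 methoxy group against which the C5 benzyloxy group (meta/para to the aryne carbons) has only a weak influence, and it needs capture of 20 by the aldehyde in preference to a proton, a second aryne or more isocyanide, secured by the surplus of non-enolisable 17, a dry medium and slow aryne release at 0 °C.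

Step 11
Reactants: 22 rac-iminoisobenzofuran
Product: 23 rac-6-(benzyloxy)-3-[2-(benzyloxy)-6-(methoxymethoxy)-4-methylphenyl]-4-methoxyisobenzofuran-1(3H)-one
Conditions: AcOH/THF/H2O, rt
Reagents that add atoms: water, O
Why: Acid hydrolysis of a cyclic imidate, in which the N-protonated tetrahedral intermediate expels tert-butylamine to give the lactone in preference to the hydroxy amide, while dilute acetic acid is too weak to cleave the aryl MOM acetal.

Step 12
Reactants: 23 rac-phthalide
Product: 27 5-(benzyloxy)-2-[2-(benzyloxy)-6-(methoxymethoxy)-4-methylbenzoyl]-3-methoxybenzoic acid, via potassium isobenzofuranolate 24 (not isolated), via potassium peroxide 25 (not isolated), via potassium keto carboxylate 26 (not isolated)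
Conditions: KN(SiMe3)2, THF, −78 °C; O2, P(OEt)3, −78 to 0 °C; cold 0.5 M HCl
Reagents that add atoms: dioxygen, O=O
Why: Carbanion autoxidation (enolate hydroxylation with O2 and P(OEt)3), in which the doubly benzylic C3–H, α to oxygen and conjugated through ring A with the lactone carbonyl, should be removed to give 24, the small O2 molecule is little hindered by the crowding, the phosphite reduces peroxide 25, and the lactol alkoxide opens irreversibly to carboxylate 26, erasing the stereocentre.

Step 13
Reactants: 27 keto acid
Product: 28 methyl 5-(benzyloxy)-2-[2-(benzyloxy)-6-(methoxymethoxy)-4-methylbenzoyl]-3-methoxybenzoate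
Conditions: MeI, K2CO3, DMF, rt
Reagents that add atoms: iodomethane, CI
Why: SN2 alkylation of the open carboxylate gives the normal keto ester, whereas acid-catalysed esterification of such a hindered aroylbenzoic acid would risk the cyclic 3-methoxyphthalide pseudo-ester.

Step 14
Reactants: 28 MOM-protected keto ester
Product: 29 methyl 5-(benzyloxy)-2-[2-(benzyloxy)-6-hydroxy-4-methylbenzoyl]-3-methoxybenzoate
Conditions: HCl (cat., 1.25 M in MeOH), MeOH/CH2Cl2, rt to 40 °C
Reagents that add atoms: none
Why: Acid-catalysed acetal exchange removes the only MOM group, aided by the hydrogen bond between the freed phenol and the ketone, while benzyl ethers and the methyl ester are inert in acidic methanol.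

Step 15
Reactants: 29 ring B phenol
Product: 30 methyl 2-[2-acetoxy-6-(benzyloxy)-4-methylbenzoyl]-5-(benzyloxy)-3-methoxybenzoate
Conditions: Ac2O, pyridine, DMAP (cat.), CH2Cl2, rt
Reagents that add atoms: acetic anhydride, CC(=O)OC(C)=O
Why: DMAP-catalysed acylation of the only free hydroxyl, where the nucleophilic catalyst overcomes the chelation and crowding of the ortho-acyl phenol.

Step 16
Reactants: 30 bis(benzyl ether) acetate
Product: 31 penibenzophenone C, methyl 2-(2-acetoxy-6-hydroxy-4-methylbenzoyl)-5-hydroxy-3-methoxybenzoate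
Conditions: H2 (1 atm), Pd/C (10 wt% Pd on carbon), EtOAc, rt
Reagents that add atoms: none
Why: Catalytic hydrogenolysis of both aryl benzyl ethers, in which the ketone with four ortho substituents is twisted and shielded from the catalyst surface, the alcohol-free neutral solvent spares the aryl acetate and methyl ester, and any acetyl shift between the two ring B oxygens is degenerate.

## Compound list

1 | phloroglucinol | Oc1cc(O)cc(O)c1 | starting material
2 | 5-(benzyloxy)benzene-1,3-diol | Oc1cc(O)cc(OCc2ccccc2)c1 | intermediate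
3 | 5-(benzyloxy)-1,3-phenylene bis(N,N-diethylcarbamate) | CCN(CC)C(=O)Oc1cc(OCc2ccccc2)cc(OC(=O)N(CC)CC)c1 | intermediate
4 | 5-(benzyloxy)-2-lithio-1,3-phenylene bis(N,N-diethylcarbamate) (not isolated) | CCN(CC)C(=O)Oc1cc(OCc2ccccc2)cc(OC(=O)N(CC)CC)c1[Li] | intermediate
5 | 5-(benzyloxy)-2-bromo-1,3-phenylene bis(N,N-diethylcarbamate) | CCN(CC)C(=O)Oc1cc(OCc2ccccc2)cc(OC(=O)N(CC)CC)c1Br | intermediate
6 | 5-(benzyloxy)-2-bromobenzene-1,3-diol | Oc1cc(OCc2ccccc2)cc(O)c1Br | intermediate
7 | 5-(benzyloxy)-2-bromo-3-methoxyphenol | COc1cc(OCc2ccccc2)cc(O)c1Br | intermediate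
8 | [5-(benzyloxy)-2-bromo-3-methoxyphenoxy]trimethylsilane (not isolated) | COc1cc(OCc2ccccc2)cc(O[Si](C)(C)C)c1Br | intermediate
9 | [5-(benzyloxy)-2-lithio-3-methoxyphenoxy]trimethylsilane (not isolated) | COc1cc(OCc2ccccc2)cc(O[Si](C)(C)C)c1[Li] | intermediate
10 | lithium 5-(benzyloxy)-3-methoxy-2-(trimethylsilyl)phenoxide (not isolated) | COc1cc(OCc2ccccc2)cc(O[Li])c1[Si](C)(C)C | intermediate
11 | 5-(benzyloxy)-3-methoxy-2-(trimethylsilyl)phenyl trifluoromethanesulfonate | COc1cc(OCc2ccccc2)cc(OS(=O)(=O)C(F)(F)F)c1[Si](C)(C)C | intermediate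
12 | orcinol (5-methylbenzene-1,3-diol) | Cc1cc(O)cc(O)c1 | starting material
13 | 3-(benzyloxy)-5-methylphenol | Cc1cc(O)cc(OCc2ccccc2)c1 | intermediate
14 | 1-(benzyloxy)-3-(methoxymethoxy)-5-methylbenzene | COCOc1cc(C)cc(OCc2ccccc2)c1 | intermediate
15 | 2-(benzyloxy)-6-(methoxymethoxy)-4-methylphenyllithium (not isolated) | COCOc1cc(C)cc(OCc2ccccc2)c1[Li] | intermediate
16 | lithium [2-(benzyloxy)-6-(methoxymethoxy)-4-methylphenyl](dimethylamino)methoxide (not isolated) | COCOc1cc(C)cc(OCc2ccccc2)c1C(O[Li])N(C)C | intermediate
17 | 2-(benzyloxy)-6-(methoxymethoxy)-4-methylbenzaldehyde | COCOc1cc(C)cc(OCc2ccccc2)c1C=O | intermediate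
18 | tert-butyl isocyanide | CC(C)(C)[N+]#[C-] | starting material
19 | 5-(benzyloxy)-3-methoxybenzyne (not isolated) | COC1=CC(OCc2ccccc2)=CC#C1 | intermediate
20 | C1 N-tert-butylnitrilium, C2 aryl anion zwitterion (not isolated) | COc1cc(OCc2ccccc2)cc(C#[N+]C(C)(C)C)[c-]1 | intermediate
21 | rac-diarylmethoxide bearing the C1 N-tert-butylnitrilium (not isolated) | COCOc1cc(C)cc(OCc2ccccc2)c1C([O-])c1c(OC)cc(OCc2ccccc2)cc1C#[N+]C(C)(C)C | intermediate
22 | rac-N-tert-butyl-6-(benzyloxy)-3-[2-(benzyloxy)-6-(methoxymethoxy)-4-methylphenyl]-4-methoxyisobenzofuran-1(3H)-imine | COCOc1cc(C)cc(OCc2ccccc2)c1C1OC(=NC(C)(C)C)c2cc(OCc3ccccc3)cc(OC)c21 | intermediate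
23 | rac-6-(benzyloxy)-3-[2-(benzyloxy)-6-(methoxymethoxy)-4-methylphenyl]-4-methoxyisobenzofuran-1(3H)-one | COCOc1cc(C)cc(OCc2ccccc2)c1C1OC(=O)c2cc(OCc3ccccc3)cc(OC)c21 | intermediate
24 | potassium 3-aryl-6-(benzyloxy)-4-methoxyisobenzofuran-1-olate (not isolated) | [K+].COCOc1cc(C)cc(OCc2ccccc2)c1C1=C2C(OC)=CC(OCc3ccccc3)=CC2=C([O-])O1 | intermediate
25 | rac-potassium salt of the 3-hydroperoxy-3-arylphthalide (not isolated) | [K+].COCOc1cc(C)cc(OCc2ccccc2)c1C1(O[O-])OC(=O)c2cc(OCc3ccccc3)cc(OC)c21 | intermediate
26 | potassium 5-(benzyloxy)-2-[2-(benzyloxy)-6-(methoxymethoxy)-4-methylbenzoyl]-3-methoxybenzoate (not isolated) | [K+].COCOc1cc(C)cc(OCc2ccccc2)c1C(=O)c1c(OC)cc(OCc2ccccc2)cc1C([O-])=O | intermediate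
27 | 5-(benzyloxy)-2-[2-(benzyloxy)-6-(methoxymethoxy)-4-methylbenzoyl]-3-methoxybenzoic acid | COCOc1cc(C)cc(OCc2ccccc2)c1C(=O)c1c(OC)cc(OCc2ccccc2)cc1C(O)=O | intermediate
28 | methyl 5-(benzyloxy)-2-[2-(benzyloxy)-6-(methoxymethoxy)-4-methylbenzoyl]-3-methoxybenzoate | COCOc1cc(C)cc(OCc2ccccc2)c1C(=O)c1c(OC)cc(OCc2ccccc2)cc1C(=O)OC | intermediate
29 | methyl 5-(benzyloxy)-2-[2-(benzyloxy)-6-hydroxy-4-methylbenzoyl]-3-methoxybenzoate | COC(=O)c1cc(OCc2ccccc2)cc(OC)c1C(=O)c1c(O)cc(C)cc1OCc1ccccc1 | intermediate
30 | methyl 2-[2-acetoxy-6-(benzyloxy)-4-methylbenzoyl]-5-(benzyloxy)-3-methoxybenzoate | COC(=O)c1cc(OCc2ccccc2)cc(OC)c1C(=O)c1c(OC(C)=O)cc(C)cc1OCc1ccccc1 | intermediate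
31 | penibenzophenone C | COC(=O)c1cc(O)cc(OC)c1C(=O)c1c(O)cc(C)cc1OC(C)=O | target

## Step count and risks

Total steps: 16. Longest linear sequence: 13 (steps 1–6, then 10–16). The ring B branch (steps 7–9) is convergent.

**Step 10 (key step).**
- Risk: the short-lived C2 aryl anion may be protonated, or captured by a second aryne or more isocyanide, before it adds to the electron-rich, doubly ortho-substituted formyl group. The union would then stop at two-component products.
- Fallback: the two ring A carbon bonds are made one at a time, starting from bromophenol 7 and aldehyde 17. The bromine of 7 already marks C2 and its oxygen marks C1.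
- Compound 7 is treated with n-BuLi (2.1 equiv, THF, −78 °C) to give lithium 5-(benzyloxy)-2-lithio-3-methoxyphenoxide F1. This is a persistent nucleophile that can be left with 17 until addition is complete, giving the phenolic benzhydrol F2.
- Selective triflation of the phenol (PhNTf2, K2CO3, DMF, rt) gives the hydroxy triflate F3.
- Carbonylative lactonisation (CO 1 atm, Pd(OAc)2, dppp, Et3N, DMF, 70 °C) lets the carbinol oxygen trap the acylpalladium species and returns to the route at phthalide 23.

**Step 12.**
- Risk: deprotonation of the crowded C3–H may be slow, or the peroxide may break down by aryl migration before it is reduced.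
- Fallback: the lactone is opened reductively, so that both benzylic carbons can be oxidised as alcohols. Starting from 23, LiAlH4 (THF, 0 °C) gives the diol F4.
- A Swern oxidation ((COCl)2, DMSO, Et3N, CH2Cl2, −78 °C) activates both hydroxyls before base is added, which avoids lactol formation and return to the phthalide. It gives the keto aldehyde F5.
- Pinnick oxidation (NaClO2, NaH2PO4, 2-methyl-2-butene, t-BuOH/H2O) returns to the route at keto acid 27.

**Step 3.**
- Risk: metalation may spread to C4/C6 or to the benzylic CH2, or a carbamoyl group may shift to carbon before the bromine source arrives.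
- Fallback: organolithium chemistry is replaced by the electrophilic bromination and selective reductive debromination used to make 2-bromoresorcinol from resorcinol. Starting from 2, Br2 (3 equiv, CHCl3, 0 °C) gives 5-(benzyloxy)-2,4,6-tribromobenzene-1,3-diol F6.
- Na2SO3/NaOH in aqueous MeOH should strip the bromines at C4 and C6, each para to a hydroxyl, and leave the one at C2, which is only ortho to the hydroxyls. This returns to the route at 6 and bypasses 3, 4 and 5.

## Further compounds

F1 | step 10 | lithium 5-(benzyloxy)-2-lithio-3-methoxyphenoxide | COc1cc(OCc2ccccc2)cc(O[Li])c1[Li]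
F2 | step 10 | rac-5-(benzyloxy)-2-{[2-(benzyloxy)-6-(methoxymethoxy)-4-methylphenyl](hydroxy)methyl}-3-methoxyphenol | COCOc1cc(C)cc(OCc2ccccc2)c1C(O)c1c(O)cc(OCc2ccccc2)cc1OC
F3 | step 10 | rac-5-(benzyloxy)-2-{[2-(benzyloxy)-6-(methoxymethoxy)-4-methylphenyl](hydroxy)methyl}-3-methoxyphenyl trifluoromethanesulfonate | COCOc1cc(C)cc(OCc2ccccc2)c1C(O)c1c(OS(=O)(=O)C(F)(F)F)cc(OCc2ccccc2)cc1OC
F4 | step 12 | rac-[2-(benzyloxy)-6-(methoxymethoxy)-4-methylphenyl][4-(benzyloxy)-2-(hydroxymethyl)-6-methoxyphenyl]methanol | COCOc1cc(C)cc(OCc2ccccc2)c1C(O)c1c(OC)cc(OCc2ccccc2)cc1CO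
F5 | step 12 | 5-(benzyloxy)-2-[2-(benzyloxy)-6-(methoxymethoxy)-4-methylbenzoyl]-3-methoxybenzaldehyde | COCOc1cc(C)cc(OCc2ccccc2)c1C(=O)c1c(OC)cc(OCc2ccccc2)cc1C=O
F6 | step 3 | 5-(benzyloxy)-2,4,6-tribromobenzene-1,3-diol | Oc1c(Br)c(O)c(Br)c(OCc2ccccc2)c1Br
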